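(The rate constants are assumed.)

Begin at late times and read the run backwards. In west, X has a half-life of 5.33 s against step 3 and L lasts about 2.35 s at the full charge of E, both far shorter than the 15 min of the run . Reckon the end, then, as a flask where each L charged has become Q or D.

- west: L 0.050 M; E 2.50 equiv; temperature 5 °C; time 15 min
- north: L 0.050 M; E 2.50 equiv; temperature 25 °C; time 15 min

    L + E → X + Z (k1 = 3.4 M⁻¹ s⁻¹, Ea1 = 48.0 kJ mol⁻¹)
    E + X → Q + Z (k2 = 6.6 M⁻¹ s⁻¹, Ea2 = 46.0 kJ mol⁻¹)
    X → D (k3 = 0.13 s⁻¹, Ea3 = 72.0 kJ mol⁻¹)
    (constants at 5 °C)

- the best flask by amount of Q, in percent of the L charged; "all alike" if 1.5 percentage points covers them all (west / north / all alike)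
- amount of Q at the end, in percent of the L charged, west
- amount of Q at the end, in percent of the L charged, north

- constants are those at 5 °C; use the activation energies for any other temperature

Compare the two exits of X. At the start in west, X goes on to Q at 0.825 s⁻¹ and falls to D at 0.13 s⁻¹. Call their ratio, 6.35, the split number: the rate of X into Q with E at its full charge over the rate of X into D. It is a selectivity factor. The share of X reaching Q at the start is the number over the number plus one, 86.4%.

One thing slows the Q exit: E is spent, one for each L and one more for each Q. Multiply the split number by the fraction of E left. Try Q at the start share: E left is 25.4%, the number falls to 1.61, and the share to 61.7%. Take the mean of the two shares for the whole run, 74.1%. Put that back once: E left is 30.4%, and Q in west comes to 76.1%.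

North speeds step 3 by 8.1 but step 2 by 3.8, so its number is 2.99 and its start share 74.9%. The same rounds pass through 30.0% of E left and a mean of 61.1%, then 35.6% left, and Q in north comes to 63.2%. Back west.

The forecast names west, with 77% (74% to 80%) for west and 64% (60% to 68%) for north, since warming “diverts more X to D and leaves the cold flask clearly ahead”. The simulation gives west as best, with Q at 77.2% in west and 63.5% in north.

Take the passing of X into D away from north and Q rises from 63.5% to 100%; that loss is the main reason Q falls short in north. Carry the number to a neighbour flask, north with 0.030 M of L and the same equivalents of E: it shrinks to 1.79, a start share of 64.2%. The same rounds give a mean of 51.1%, then 39.5% of E left and 52.8% of Q, and the neighbour flask ends with Q at 52.6%.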